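## Structural features

The target is a flavanone. A benzene ring A is fused to a 2,3-dihydropyran-4-one ring C (O1, C2, C3, C4, C4a, C8a), and C2 carries a 4-hydroxyphenyl ring B. Ring A is pentasubstituted: O1 at C8a, the C4 carbonyl at C4a, 3-methylbut-2-enyl (prenyl) groups at C6 and C8, and a free hydroxyl at C7 between them; only C5 bears hydrogen. C2 is the only stereocentre and has the S configuration. It is benzylic and β to the C4 ketone, so it can be lost by retro-oxa-Michael opening to the chalcone, most easily under base once the 4'-hydroxyl is free. The two trisubstituted alkenes are the fragile groups: protic or Lewis acids add across them or let the C7 hydroxyl close a chroman ring, and hydrogenation and strong oxidants are excluded. The real difficulty is a regiodefined ring A (two C-prenyl groups, two oxygens that must be told apart), which direct prenylation of a resorcinol does not deliver, together with a C2 centre that must be set and then kept. The key step uses the contiguous array C8a(O1)–C8(prenyl)–C7(OH)–C6(prenyl): C8a and C8 map onto the two carbons of a siloxyalkyne carrying one prenyl group, and C7, C4a, C5 and C6 onto a vinylketene carrying the other. Atom mapping of the two precursors onto the benzannulation product confirms that their structures need no correction.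

## Logic of the disconnections

25 goes back to 24 by cutting only two O–C bonds of protecting groups, the acetal at O7 and the acetyl at O4'. Both fall to dilute acid in methanol in one operation, so no base meets the finished flavanone. The forward step must be cold and dilute enough to leave both prenyl groups untouched.

24 is cut at C4–C4a to give 22 (through 23). Ring C closes by intramolecular acylation; C4a is the only free position ortho to O1 and is para to the O7 ether, so regiochemistry is not in question. The cut reduces the bicycle to an aryl ether of a 3-arylpropanoic acid. The forward step must activate the acid without strong acid, and the benzylic C2–O1 bond must not ionise. For that reason the O4' group is an electron-poor acetate rather than an ether.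

22 goes back to 21 by cutting the O–allyl bond of the ester. The allyl ester lets the acid be released by zerovalent palladium under neutral conditions. Hydroxide is avoided because it would cleave the aryl acetate and could expel the phenoxide from the ester enolate, destroying C2.

21 is cut at O1–C2 into 16 and 20. This is the convergent cut: ring A with differentiated oxygens on one side, the stereocentre on the other. The forward step is an etherification with inversion, so 20 must be R. The step has to outrun β-elimination and must stay on the SN2 path, which the ring B acetate supports.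

20 goes back to 19 by removing the carbinol hydrogen (ketone reduction under catalyst control), and 19 is cut between the aroyl carbon and C3 to give 17. The gain is an achiral, two-operation fragment. The forward reduction must tolerate the allyl ester and the aryl acetate.

16 goes back to 15 by cutting O–Si, and 15 to 14 by cutting the O–CH2 bond of the acetal. This pair of operations exchanges which oxygen is free: the phenol of 14 becomes the protected O7, and the silyl ether becomes the nucleophilic O1. The forward steps must alkylate a phenol flanked by two prenyl groups and remove silicon without touching the acetal.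

14 is cut at four ring bonds, C4a–C5, C7–C8, C8a–C4a and C6–C7, giving 9 and 5 (through 10, 11, 12 and 13). All of ring A, both prenyl positions and the differentiation of the two oxygens come from one operation on two acyclic pieces. The forward step needs one orientation of ketene–alkyne union and light that the skipped diene and the product phenol do not absorb.

9 goes back to 7 by cutting the C=N2 bond (through 8), 7 is cut at its C3=C4 alkene to 6 and a stabilised ylide, and 6 goes back to 2 by reduction level. The E geometry comes from the stabilised ylide. The forward steps must not move the 1,4-diene into conjugation.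

5 is cut at O–Si to 4, and 4 is traced through 3 to 2 by removing the one carbon that becomes the oxygen-bearing alkyne carbon. Both halves of ring A therefore come from 2. The forward step must add a carbenoid to an ester with an acidic methylene faster than it deprotonates it.

2 goes back to 1 by cutting the O–ethyl bond. The forward esterification must avoid acid, which would lactonise 1.

## Other disconnections considered

Alternative 1: The cut is at the two side-chain C=C bonds, so both prenyl groups are traced to allyl groups. In the forward direction the (S)-6,8-diallyl flavanone A1 undergoes twofold cross-metathesis with 2-methylbut-2-ene A2 under the second-generation Grubbs catalyst RuCl2(H2IMes)(PCy3)(=CHPh) to give A3. In its favour, the acid-sensitive trisubstituted alkenes are introduced last and under neutral conditions; on this point it is better than the chosen plan, which carries both prenyl groups through acylation and deprotection. The reaction class is dependable for allyl-to-prenyl conversion. Against it, the regiochemical problem is only moved: two allyl groups must be placed on C6 and C8 by two successive O-allylation and aromatic Claisen sequences at high temperature, and C2 would have to survive that heating or be set afterwards. The metathesis itself sets nothing at C2. The core would come from a cheap resorcinol-derived ketone, so on starting-material cost it is equal or better. Once two rearrangements, the metathesis and a separate asymmetric step are counted, the length is similar to the chosen route. It also lacks the single operation that fixes the ring A pattern through bond polarity.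

Alternative 2: The cut is at O1–C8a. In the forward direction the C2 hydroxyl of the bromo anti-1,3-diol A4 couples with the C8a bromide under CuI with a phenanthroline ligand and Cs2CO3, closing ring C as the flavan-4-ol A5, which must then be oxidised at C4. In its favour, C2 is set on an open chain by reduction chemistry and carried with retention; this is better than the chosen plan, which inverts a benzylic centre and has to suppress elimination. No electrophilic acylation is run in the presence of prenyl groups, also a point in its favour. Only the C2 hydroxyl can reach C8a in a six-membered ring, so chemoselectivity between the two hydroxyls is secure. Against it, A4 contains a pentasubstituted ring A bromide, so the ring A regiochemistry problem is untouched and made harder by the extra halogen. The bromide is flanked on both sides, a poor substrate for oxidative addition to monovalent copper, and hot carbonate invites retro-aldol cleavage or dehydration of the benzylic diol. The C4 stereocentre is made only to be destroyed. Overall the sequence is longer than the chosen one.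

Alternative 3: The cut is at C5–C6 and C8–C8a, using the hidden symmetry of ring A. In the forward direction the enolate of the symmetric ketone A6 displaces ethoxide from the malonate A7, and under alkoxide the second α-carbon attacks an ester carbonyl; aromatisation gives the resorcylate A8. In its favour, the symmetry of A6 makes the regiochemistry automatic, and the chemistry is ground-state and scalable with no diazo compound and no photochemistry; on safety and scale it is better than the chosen plan. C4a already bears the carbon that becomes C4, so no Friedel–Crafts step is needed, also better. The two hydroxyls are told apart by chelation to the ester, which is equal to the phenol/silyl ether differentiation of the chosen plan. Against it, the ester still has to be extended by C3 and C2, and C2 then has to be set by a catalytic asymmetric conjugate addition or cyclisation on a hindered chromone or chalcone, which is less direct than coupling with a preformed chiral alcohol. A6 itself needs a double prenylation. Ring A is reached in fewer steps than in the chosen route, but the steps after the annulation are more numerous, so the totals are comparable.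

Key step: step 5

Assumption: 4-methylpent-3-enoic acid and 4-(chlorocarbonyl)phenyl acetate are taken as purchasable; flavanone numbering (O1, C2–C4, C4a, C5–C8, C8a, primed positions for ring B) is used for every intermediate that contains ring A.

## Route

Step 1
Reactants: 1 4-methylpent-3-enoic acid
Product: 2 ethyl 4-methylpent-3-enoate
Conditions: EtI, K2CO3, DMF, rt
Reagents that add atoms: iodoethane, CCI
Why: SN2 O-alkylation of the carboxylate; basic conditions avoid the acid-catalysed lactonisation and double-bond migration that a Fischer esterification of this β,γ-unsaturated acid would risk.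

Step 2
Reactants: 2 ethyl 4-methylpent-3-enoate
Product: 5 triisopropyl[(5-methylhex-4-en-1-yn-1-yl)oxy]silane, via lithium dibromoenolate 3 (not isolated), via lithium ynolate 4 (not isolated)
Conditions: CH2Br2, lithium 2,2,6,6-tetramethylpiperidide, THF, −78 °C, then 2; LiN(SiMe3)2; n-BuLi, −78 °C → rt; i-Pr3SiOTf, −78 → 0 °C
Reagents that add atoms: dibromomethane, BrCBr; triisopropylsilyl trifluoromethanesulfonate, CC(C)[Si](OS(=O)(=O)C(F)(F)F)(C(C)C)C(C)C
Why: Kowalski ester homologation: the preformed carbenoid LiCHBr2 adds to the ester, the dibromoketone enolate 3 undergoes bromine–lithium exchange and 1,2-shift to ynolate 4, and the bulky silyl triflate should silylate on oxygen; preforming the carbenoid cold is meant to keep addition ahead of enolisation of the allylic methylene.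

Step 3
Reactants: 2 ethyl 4-methylpent-3-enoate
Product: 7 (E)-7-methylocta-3,6-dien-2-one, via 4-methylpent-3-enal 6 (not isolated)
Conditions: i-Bu2AlH, CH2Cl2, −78 °C; MeOH, aq. potassium sodium tartrate; then Ph3P=CHC(O)CH3, CH2Cl2, rt
Reagents that add atoms: 1-(triphenyl-λ5-phosphanylidene)propan-2-one, CC(=O)C=P(c1ccccc1)(c1ccccc1)c1ccccc1
Why: Partial reduction through the stable aluminium hemiacetal, then Wittig olefination of the crude aldehyde with a ketone-stabilised ylide, which should give the E enone and is too weakly basic to move the β,γ-alkene into conjugation.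

Step 4
Reactants: 7 (E)-7-methylocta-3,6-dien-2-one
Product: 9 (E)-1-diazo-7-methylocta-3,6-dien-2-one, via trifluoroacetyl diketone 8 (not isolated)
Conditions: LiN(SiMe3)2, THF, −78 °C; CF3CO2CH2CF3; aq. HCl; then MsN3, Et3N, H2O, MeCN, rt
Reagents that add atoms: methanesulfonyl azide, CS(=O)(=O)N=[N+]=[N-]
Why: Detrifluoroacetylative diazo transfer: kinetic deprotonation at the methyl group and trifluoroacetylation give 8, whose activated methylene takes the diazo group from the sulfonyl azide with loss of the trifluoroacetyl group; this is the standard entry to α,β-unsaturated diazoketones, for which acid chloride/diazomethane routes fail.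

Step 5
Reactants: 9 (E)-1-diazo-7-methylocta-3,6-dien-2-one; 5 triisopropyl[(5-methylhex-4-en-1-yn-1-yl)oxy]silane
Product: 14 2,6-bis(3-methylbut-2-en-1-yl)-3-{[tri(propan-2-yl)silyl]oxy}phenol, via vinylketene 10 (not isolated), via 4-alkenylcyclobutenone 11 (not isolated), via dienylketene 12 (not isolated), via cyclohexadienone 13 (not isolated)
Conditions: 5 (1.5 equiv), ClCH2CH2Cl, hν (Pyrex filter, λ > 300 nm), rt; then 80 °C, dark
Reagents that add atoms: none
Why: Light expels dinitrogen from 9 and the alkenyl group shifts to the former diazo carbon (Wolff rearrangement), which forms C4a–C5 and gives vinylketene 10. The electron-rich, prenyl-bearing carbon of 5 bonds to the ketene carbonyl carbon and the siloxy carbon to the ketene α-carbon in a [2+2] cycloaddition, forming C7–C8 and C8a–C4a in cyclobutenone 11. Four-electron conrotatory opening of 11, by light or on warming, gives dienylketene 12, and a six-electron disrotatory electrocyclisation forms C6–C7 and closes ring A as cyclohexadienone 13, which tautomerises to 14. The closest known reaction type is the Danheiser benzannulation in its photochemical Wolff variant with siloxyalkynes. Ring A is thus closed in a pericyclic mode, a 6π electrocyclisation of a (Z)-dienylketene, and no stereocentre remains because the sp3 centres of 11 and 13 are lost on aromatisation. The step needs one orientation of ketene–alkyne union; the oxygen-induced polarisation of the siloxyalkyne secures it, placing one prenyl group between the two oxygens and leaving the C7 oxygen as free phenol and O1 as silyl ether. It also needs chemoselectivity: the E alkene keeps the carbene and ketene carbons out of reach of the tethered prenyl alkene, Pyrex-filtered light is not absorbed by the isolated alkenes or by phenol 14, and the excess of 5 should limit acylation of 14 by 10.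

Step 6
Reactants: 14 2,6-bis(3-methylbut-2-en-1-yl)-3-{[tri(propan-2-yl)silyl]oxy}phenol
Product: 15 triisopropyl[3-(methoxymethoxy)-2,4-bis(3-methylbut-2-en-1-yl)phenoxy]silane
Conditions: NaH, MOMCl, THF–DMF, 0 °C → rt
Reagents that add atoms: chloromethyl methyl ether, COCCl
Why: Williamson-type O-alkylation of the sodium phenoxide; the small, highly reactive chloromethyl ether should reach the oxygen flanked by two prenyl groups, and the resulting acetal keeps ring A electron-rich for the later acylation.

Step 7
Reactants: 15 triisopropyl[3-(methoxymethoxy)-2,4-bis(3-methylbut-2-en-1-yl)phenoxy]silane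
Product: 16 3-(methoxymethoxy)-2,4-bis(3-methylbut-2-en-1-yl)phenol
Conditions: Bu4NF, AcOH, THF, 0 °C → rt
Reagents that add atoms: none
Why: Fluoride-induced cleavage of the aryl silyl ether; buffering with acetic acid avoids a free electron-rich phenoxide and leaves the acetal and alkenes untouched.

Step 8
Reactants: 17 4-(chlorocarbonyl)phenyl acetate
Product: 19 prop-2-en-1-yl 3-(4-acetoxyphenyl)-3-oxopropanoate, via acyl Meldrum's acid 18 (not isolated)
Conditions: Meldrum's acid, pyridine, CH2Cl2, 0 °C → rt; then allyl alcohol, toluene, 90 °C
Reagents that add atoms: 2,2-dimethyl-1,3-dioxane-4,6-dione, CC1(C)OC(=O)CC(=O)O1; prop-2-en-1-ol, C=CCO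
Why: C-acylation of Meldrum's acid, then thermal fragmentation of 18 to an acylketene that is trapped by the alcohol; the neutral alcoholysis should spare the aryl acetate.

Step 9
Reactants: 19 prop-2-en-1-yl 3-(4-acetoxyphenyl)-3-oxopropanoate
Product: 20 prop-2-en-1-yl (3R)-3-(4-acetoxyphenyl)-3-hydroxypropanoate
Conditions: RuCl[(R,R)-TsDPEN](p-cymene) (1 mol%), HCO2H–Et3N (5:2), 30 °C
Reagents that add atoms: none
Why: Noyori asymmetric transfer hydrogenation of an aryl ketone; the (R,R)-diamine complex delivers hydride through the six-membered outer-sphere transition state, with the aryl group held against the arene ligand, to give the R carbinol, and an outer-sphere hydride donor does not reduce the allyl ester alkene.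

Step 10
Reactants: 16 3-(methoxymethoxy)-2,4-bis(3-methylbut-2-en-1-yl)phenol; 20 prop-2-en-1-yl (3R)-3-(4-acetoxyphenyl)-3-hydroxypropanoate
Product: 21 prop-2-en-1-yl (3S)-3-(4-acetoxyphenyl)-3-[3-(methoxymethoxy)-2,4-bis(3-methylbut-2-en-1-yl)phenoxy]propanoate
Conditions: PPh3, DIAD, toluene, 0 °C → rt
Reagents that add atoms: none
Why: Mitsunobu etherification: the phenoxide displaces the alkoxyphosphonium group in an SN2 step with inversion, which turns the R alcohol into the S ether and so sets C2; the acetoxy group on ring B is a much weaker cation stabiliser than an ether, which together with the non-polar solvent should keep the reaction off the ionisation path.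

Step 11
Reactants: 21 prop-2-en-1-yl (3S)-3-(4-acetoxyphenyl)-3-[3-(methoxymethoxy)-2,4-bis(3-methylbut-2-en-1-yl)phenoxy]propanoate
Product: 22 (3S)-3-(4-acetoxyphenyl)-3-[3-(methoxymethoxy)-2,4-bis(3-methylbut-2-en-1-yl)phenoxy]propanoic acid
Conditions: Pd(PPh3)4 (3 mol%), PhNHMe, THF, rt
Reagents that add atoms: none
Why: Tsuji–Trost deallylation: zerovalent palladium ionises the allyl ester and the aniline traps the π-allyl fragment; no hydroxide is present, so the aryl acetate survives and the β-aryloxy ester cannot undergo E1cB loss of the phenoxide.

Step 12
Reactants: 22 (3S)-3-(4-acetoxyphenyl)-3-[3-(methoxymethoxy)-2,4-bis(3-methylbut-2-en-1-yl)phenoxy]propanoic acid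
Product: 24 4-[(2S)-7-(methoxymethoxy)-6,8-bis(3-methylbut-2-en-1-yl)-4-oxo-3,4-dihydro-2H-chromen-2-yl]phenyl acetate, via mixed trifluoroacetic anhydride 23 (not isolated)
Conditions: (CF3CO)2O, CH2Cl2, 0 °C → rt
Reagents that add atoms: none
Why: Intramolecular Friedel–Crafts acylation through the mixed anhydride; C4a is ortho to O1 and para to the O7 acetal, so this doubly activated position should be acylated without a Lewis acid, closing the six-membered ring C while C2 is untouched.

Step 13
Reactants: 24 4-[(2S)-7-(methoxymethoxy)-6,8-bis(3-methylbut-2-en-1-yl)-4-oxo-3,4-dihydro-2H-chromen-2-yl]phenyl acetate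
Product: 25 (2S)-7-hydroxy-2-(4-hydroxyphenyl)-6,8-bis(3-methylbut-2-en-1-yl)-2,3-dihydro-4H-chromen-4-one
Conditions: HCl (1.25 M in MeOH), rt
Reagents that add atoms: none
Why: Acid-catalysed acetal exchange removes the methoxymethyl group and acid-catalysed transesterification removes the aryl acetate in one operation; dilute acid at room temperature is the usual way to unmask prenylated phenols, and the absence of base protects C2 from ring opening.

## Compound list

1 | 4-methylpent-3-enoic acid | CC(C)=CCC(=O)O | starting material
2 | ethyl 4-methylpent-3-enoate | CCOC(=O)CC=C(C)C | intermediate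
3 | lithium 1,1-dibromo-5-methylhexa-1,4-dien-2-olate | [Li]OC(CC=C(C)C)=C(Br)Br | intermediate
4 | lithium 5-methylhex-4-en-1-yn-1-olate | [Li]OC#CCC=C(C)C | intermediate
5 | triisopropyl[(5-methylhex-4-en-1-yn-1-yl)oxy]silane | CC(C)=CCC#CO[Si](C(C)C)(C(C)C)C(C)C | intermediate
6 | 4-methylpent-3-enal | CC(C)=CCC=O | intermediate
7 | (E)-7-methylocta-3,6-dien-2-one | CC(=O)/C=C/CC=C(C)C | intermediate
8 | (E)-1,1,1-trifluoro-9-methyldeca-5,8-diene-2,4-dione | CC(C)=CC/C=C/C(=O)CC(=O)C(F)(F)F | intermediate
9 | (E)-1-diazo-7-methylocta-3,6-dien-2-one | CC(C)=CC/C=C/C(=O)C=[N+]=[N-] | intermediate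
10 | (3E)-7-methylocta-1,3,6-trien-1-one | O=C=C/C=C/CC=C(C)C | intermediate
11 | 2-(3-methylbut-2-en-1-yl)-4-[(1E)-5-methylhexa-1,4-dien-1-yl]-3-{[tri(propan-2-yl)silyl]oxy}cyclobut-2-en-1-one (racemic) | O=C1C(CC=C(C)C)=C(O[Si](C(C)C)(C(C)C)C(C)C)C1/C=C/CC=C(C)C | intermediate
12 | (3E,5E)-9-methyl-2-(3-methylbut-2-en-1-yl)-3-{[tri(propan-2-yl)silyl]oxy}deca-1,3,5,8-tetraen-1-one | O=C=C(CC=C(C)C)/C(O[Si](C(C)C)(C(C)C)C(C)C)=C\C=C\CC=C(C)C | intermediate
13 | 2,6-bis(3-methylbut-2-en-1-yl)-3-{[tri(propan-2-yl)silyl]oxy}cyclohexa-2,4-dien-1-one (racemic) | O=C1C(CC=C(C)C)=C(O[Si](C(C)C)(C(C)C)C(C)C)C=CC1CC=C(C)C | intermediate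
14 | 2,6-bis(3-methylbut-2-en-1-yl)-3-{[tri(propan-2-yl)silyl]oxy}phenol | CC(C)=CCc1ccc(O[Si](C(C)C)(C(C)C)C(C)C)c(CC=C(C)C)c1O | intermediate
15 | triisopropyl[3-(methoxymethoxy)-2,4-bis(3-methylbut-2-en-1-yl)phenoxy]silane | CC(C)=CCc1ccc(O[Si](C(C)C)(C(C)C)C(C)C)c(CC=C(C)C)c1OCOC | intermediate
16 | 3-(methoxymethoxy)-2,4-bis(3-methylbut-2-en-1-yl)phenol | CC(C)=CCc1ccc(O)c(CC=C(C)C)c1OCOC | intermediate
17 | 4-(chlorocarbonyl)phenyl acetate | CC(=O)Oc1ccc(cc1)C(Cl)=O | starting material
18 | 4-[(2,2-dimethyl-4,6-dioxo-1,3-dioxan-5-yl)carbonyl]phenyl acetate | CC(=O)Oc1ccc(cc1)C(=O)C1C(=O)OC(C)(C)OC1=O | intermediate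
19 | prop-2-en-1-yl 3-(4-acetoxyphenyl)-3-oxopropanoate | C=CCOC(=O)CC(=O)c1ccc(OC(C)=O)cc1 | intermediate
20 | prop-2-en-1-yl (3R)-3-(4-acetoxyphenyl)-3-hydroxypropanoate | C=CCOC(=O)C[C@@H](O)c1ccc(OC(C)=O)cc1 | intermediate
21 | prop-2-en-1-yl (3S)-3-(4-acetoxyphenyl)-3-[3-(methoxymethoxy)-2,4-bis(3-methylbut-2-en-1-yl)phenoxy]propanoate | C=CCOC(=O)C[C@H](Oc1ccc(CC=C(C)C)c(OCOC)c1CC=C(C)C)c1ccc(OC(C)=O)cc1 | intermediate
22 | (3S)-3-(4-acetoxyphenyl)-3-[3-(methoxymethoxy)-2,4-bis(3-methylbut-2-en-1-yl)phenoxy]propanoic acid | OC(=O)C[C@H](Oc1ccc(CC=C(C)C)c(OCOC)c1CC=C(C)C)c1ccc(OC(C)=O)cc1 | intermediate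
23 | (3S)-3-(4-acetoxyphenyl)-3-[3-(methoxymethoxy)-2,4-bis(3-methylbut-2-en-1-yl)phenoxy]propanoic trifluoroacetic anhydride | FC(F)(F)C(=O)OC(=O)C[C@H](Oc1ccc(CC=C(C)C)c(OCOC)c1CC=C(C)C)c1ccc(OC(C)=O)cc1 | intermediate
24 | 4-[(2S)-7-(methoxymethoxy)-6,8-bis(3-methylbut-2-en-1-yl)-4-oxo-3,4-dihydro-2H-chromen-2-yl]phenyl acetate | CC(C)=CCc1cc2c(c(CC=C(C)C)c1OCOC)O[C@H](c1ccc(OC(C)=O)cc1)CC2=O | intermediate
25 | (2S)-7-hydroxy-2-(4-hydroxyphenyl)-6,8-bis(3-methylbut-2-en-1-yl)-2,3-dihydro-4H-chromen-4-one | CC(C)=CCc1cc2c(c(CC=C(C)C)c1O)O[C@H](c1ccc(O)cc1)CC2=O | target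

## Step count and least certain steps

Total step count: 13. Longest linear sequence: 10 steps (steps 1, 3, 4, 5, 6, 7, 10, 11, 12, 13).

Step 5 (key step). The most likely failure is loss of material through secondary photochemistry and through acylation of the newly formed phenol by the vinylketene. The enone of 9 can undergo E/Z isomerisation in competition with loss of dinitrogen, the 1,4-diene is itself a chromophore at shorter wavelengths, and 14 is a nucleophile towards 10. The fallback removes light and the diazo group. It sets out from 5 and returns at 14. The partner is made separately: [2+2] cycloaddition of ethoxyacetylene with the ketene from 5-methylhex-4-enoyl chloride and Et3N should give 3-ethoxy-4-(3-methylbut-2-en-1-yl)cyclobut-2-en-1-one F1, and reduction with i-Bu2AlH followed by dilute acid should transpose it to 4-(3-methylbut-2-en-1-yl)cyclobut-2-en-1-one F2. Heating F2 with 5 in toluene at 80 °C in the dark should open F2 to the same vinylketene 10, which then runs through 11, 12 and 13 to 14 as in the thermal form of the benzannulation.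

Step 2. The most likely failure is deprotonation of the ester at its doubly activated methylene instead of carbenoid addition, followed by base-induced migration of the alkene; the α-hydrogens of 2 are both allylic and α to the ester. The fallback replaces the carbenoid rearrangement by oxidation of an acetylide. It sets out from 6 (made from 2 as in step 3) and returns at 4, which is silylated to 5 as in step 2. Corey–Fuchs olefination of 6 with CBr4 and PPh3 should give 1,1-dibromo-5-methylhexa-1,4-diene F3. Two equivalents of n-BuLi at −78 °C should convert F3 into lithium 5-methylhex-4-en-1-yn-1-ide F4, and oxidation of F4 with t-BuOOLi should give ynolate 4.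

Step 4. The most likely failure is deprotonation of 7 at the doubly allylic C5 instead of the methyl group, which would lead to conjugated dienones and scrambled alkene geometry; that methylene is the thermodynamically more acidic site. The fallback never exposes the skipped dienone to a strong base. It sets out from 6 and returns at 9. Horner–Wadsworth–Emmons olefination of 6 with the anion of diethyl (3-diazo-2-oxopropyl)phosphonate (NaH, THF, 0 °C) should give the E diazoketone 9 directly, so that steps 3 and 4 merge.

Step 10. The most likely failure is β-elimination of the activated alcohol to a cinnamate, with partial ionisation at the benzylic carbon and erosion of enantiomeric purity as the second risk; the oxyphosphonium group is β to an ester and on a benzylic carbon. The fallback sets C2 by a catalyst-controlled C–C bond formation. It sets out from 16 and returns at 24. ortho-Formylation with MgCl2, Et3N and paraformaldehyde should give 2-hydroxy-4-(methoxymethoxy)-3,5-bis(3-methylbut-2-en-1-yl)benzaldehyde F5. Addition of MeMgBr should give 1-[2-hydroxy-4-(methoxymethoxy)-3,5-bis(3-methylbut-2-en-1-yl)phenyl]ethan-1-ol F6, and MnO2 should oxidise it to 1-[2-hydroxy-4-(methoxymethoxy)-3,5-bis(3-methylbut-2-en-1-yl)phenyl]ethan-1-one F7. Condensation with dimethylformamide dimethyl acetal should give (E)-3-(dimethylamino)-1-[2-hydroxy-4-(methoxymethoxy)-3,5-bis(3-methylbut-2-en-1-yl)phenyl]prop-2-en-1-one F8, which should close under pyridinium p-toluenesulfonate to 7-(methoxymethoxy)-6,8-bis(3-methylbut-2-en-1-yl)-4H-chromen-4-one F9. Asymmetric conjugate addition of 4-acetoxyphenylboronic acid to F9 with Pd(OCOCF3)2 and a t-BuPyOx ligand, using the ligand enantiomer that delivers the 2S product, should give 24.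

Step 12. The most likely failure is protonation of a prenyl alkene or loss of the O7 acetal by the liberated trifluoroacetic acid, followed by chroman formation. The fallback uses an electrophile that works in the presence of a base. It sets out from 22 and returns at 24. Coupling with one equivalent of dimethylamine (EDC, HOBt, −20 °C, so that the aryl acetate is not aminolysed) should give 4-{(1S)-3-(dimethylamino)-1-[3-(methoxymethoxy)-2,4-bis(3-methylbut-2-en-1-yl)phenoxy]-3-oxopropyl}phenyl acetate F10. Activation with Tf2O and 2-fluoropyridine at −78 → 0 °C should bring about a Vilsmeier–Haack-type cyclisation at C4a to the iminium salt N-[(2S)-2-(4-acetoxyphenyl)-7-(methoxymethoxy)-6,8-bis(3-methylbut-2-en-1-yl)-2,3-dihydro-4H-chromen-4-ylidene]-N-methylmethanaminium trifluoromethanesulfonate F11, and aqueous NaHCO3 should hydrolyse F11 to 24.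

## Further compounds

F1 | step 5 | 3-ethoxy-4-(3-methylbut-2-en-1-yl)cyclobut-2-en-1-one (racemic) | CCOC1=CC(=O)C1CC=C(C)C
F2 | step 5 | 4-(3-methylbut-2-en-1-yl)cyclobut-2-en-1-one (racemic) | O=C1C=CC1CC=C(C)C
F3 | step 2 | 1,1-dibromo-5-methylhexa-1,4-diene | BrC(Br)=CCC=C(C)C
F4 | step 2 | lithium 5-methylhex-4-en-1-yn-1-ide | [Li]C#CCC=C(C)C
F0 | step 4 | none | none
F5 | step 10 | 2-hydroxy-4-(methoxymethoxy)-3,5-bis(3-methylbut-2-en-1-yl)benzaldehyde | O=Cc1cc(CC=C(C)C)c(OCOC)c(CC=C(C)C)c1O
F6 | step 10 | 1-[2-hydroxy-4-(methoxymethoxy)-3,5-bis(3-methylbut-2-en-1-yl)phenyl]ethan-1-ol (racemic) | CC(O)c1cc(CC=C(C)C)c(OCOC)c(CC=C(C)C)c1O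
F7 | step 10 | 1-[2-hydroxy-4-(methoxymethoxy)-3,5-bis(3-methylbut-2-en-1-yl)phenyl]ethan-1-one | CC(=O)c1cc(CC=C(C)C)c(OCOC)c(CC=C(C)C)c1O
F8 | step 10 | (E)-3-(dimethylamino)-1-[2-hydroxy-4-(methoxymethoxy)-3,5-bis(3-methylbut-2-en-1-yl)phenyl]prop-2-en-1-one | CN(C)/C=C/C(=O)c1cc(CC=C(C)C)c(OCOC)c(CC=C(C)C)c1O
F9 | step 10 | 7-(methoxymethoxy)-6,8-bis(3-methylbut-2-en-1-yl)-4H-chromen-4-one | CC(C)=CCc1cc2C(=O)C=COc2c(CC=C(C)C)c1OCOC
F10 | step 12 | 4-{(1S)-3-(dimethylamino)-1-[3-(methoxymethoxy)-2,4-bis(3-methylbut-2-en-1-yl)phenoxy]-3-oxopropyl}phenyl acetate | CN(C)C(=O)C[C@H](Oc1ccc(CC=C(C)C)c(OCOC)c1CC=C(C)C)c1ccc(OC(C)=O)cc1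
F11 | step 12 | N-[(2S)-2-(4-acetoxyphenyl)-7-(methoxymethoxy)-6,8-bis(3-methylbut-2-en-1-yl)-2,3-dihydro-4H-chromen-4-ylidene]-N-methylmethanaminium trifluoromethanesulfonate | CC(C)=CCc1cc2c(c(CC=C(C)C)c1OCOC)O[C@H](c1ccc(OC(C)=O)cc1)CC2=[N+](C)C.[O-]S(=O)(=O)C(F)(F)F
A1 | alternative 1 | (2S)-2-{4-[(tert-butyldimethylsilyl)oxy]phenyl}-7-hydroxy-6,8-di(prop-2-en-1-yl)-2,3-dihydro-4H-chromen-4-one | C=CCc1cc2c(c(CC=C)c1O)O[C@H](c1ccc(O[Si](C)(C)C(C)(C)C)cc1)CC2=O
A2 | alternative 1 | 2-methylbut-2-ene | CC=C(C)C
A3 | alternative 1 | (2S)-2-{4-[(tert-butyldimethylsilyl)oxy]phenyl}-7-hydroxy-6,8-bis(3-methylbut-2-en-1-yl)-2,3-dihydro-4H-chromen-4-one | CC(C)=CCc1cc2c(c(CC=C(C)C)c1O)O[C@H](c1ccc(O[Si](C)(C)C(C)(C)C)cc1)CC2=O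
A4 | alternative 2 | (1S,3S)-1-[2-bromo-4-(methoxymethoxy)-3,5-bis(3-methylbut-2-en-1-yl)phenyl]-3-[4-(methoxymethoxy)phenyl]propane-1,3-diol | CC(C)=CCc1cc([C@@H](O)C[C@H](O)c2ccc(OCOC)cc2)c(Br)c(CC=C(C)C)c1OCOC
A5 | alternative 2 | (2S,4S)-7-(methoxymethoxy)-2-[4-(methoxymethoxy)phenyl]-6,8-bis(3-methylbut-2-en-1-yl)-3,4-dihydro-2H-chromen-4-ol | CC(C)=CCc1cc2c(c(CC=C(C)C)c1OCOC)O[C@H](c1ccc(OCOC)cc1)C[C@@H]2O
A6 | alternative 3 | 2,10-dimethylundeca-2,9-dien-6-one | CC(C)=CCCC(=O)CCC=C(C)C
A7 | alternative 3 | diethyl 2-(ethoxymethylidene)propanedioate | CCOC=C(C(=O)OCC)C(=O)OCC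
A8 | alternative 3 | ethyl 2,4-dihydroxy-3,5-bis(3-methylbut-2-en-1-yl)benzoate | CCOC(=O)c1cc(CC=C(C)C)c(O)c(CC=C(C)C)c1O
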